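**Retrosynthetic overview**
1. The target comes from hydrogenation and O-debenzylation of a C3-butenolide, whose C3–C18 bond is made last by an intermolecular vinylogous Mannich reaction between a 2-silyloxyfuran and the iminium ion obtained by partial reduction of a tetracyclic lactam.
2. Lactone B is built on a tricyclic keto-lactam by α-methylenation, 1,2-reduction, Mitsunobu acrylation, ring-closing metathesis and hydrogenation, then α-hydroxylation, O-benzylation and α-methylation.
3. The azepane comes from ring-closing metathesis of an N-allyl/C-allyl spiro-enone and cis-hydrogenation; the enone comes from a Stork–Danheiser allyl addition to a vinylogous ester.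
4. Ring A comes from a Dieckmann-type cyclisation of a γ-keto ester, itself made by a sulfinyl-ketimine Mannich reaction of an α-ketoglutarate imine with pentan-2-one; this sets C9a, from which every other centre is relayed.
5. Ring order: pyrrolidinone, ring A, azepane, lactone B, side-chain lactone.

Assumption: the Mannich addition in step 2 follows the usual sulfinyl-oxygen-chelated chair model on the E-ketimine (sulfinyl anti to the ester); the sulfinamide enantiomer that gives the (S) quaternary carbon is assigned by a test reaction.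

Locants for the polycyclic compounds: pyrrolidine N4–C3–C2–C1–C9a; azepane N4–C5–C6–C7–C8–C9–C9a; ring A C9a–C9–C10–C11–C12 (ethyl on C10, oxygen on C11); lactone B C11–O–C14(=O)–C13–C12; side-chain lactone on C3: C18(O)–C19–C20–C21(=O). β is the face of ring A that carries C1; α is the face that carries N4.

**Route**

Step 1
Reactants: 1 diethyl 2-oxopentanedioate; 2 2-methylpropane-2-sulfinamide, its enantiomer chosen to give (2S)-7 in step 2
Product: 3 diethyl (E)-2-[(tert-butylsulfinyl)imino]pentanedioate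
Conditions: Ti(OEt)4 (2 equiv), THF, 50 °C
Reagents that add atoms: none
Why: Ellman condensation of the activated α-keto ester with the sulfinamide, Ti(OEt)4 serving as Lewis acid and water scavenger (ethoxide matches the ethyl esters).

Step 2
Reactants: 3 diethyl (E)-2-[(tert-butylsulfinyl)imino]pentanedioate; 4 pentan-2-one
Product: 7 diethyl (2S)-2-[(tert-butylsulfinyl)amino]-2-(2-oxopentyl)pentanedioate, via lithium pent-1-en-2-olate 5 (not isolated), via triisopropoxytitanium enolate 6 (not isolated)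
Conditions: 4, LiN(iPr)2, THF, −78 °C; ClTi(OiPr)3; then 3, −78 °C
Reagents that add atoms: none
Why: intermolecular Mannich addition of the kinetic methyl-ketone enolate (as its less basic titanium enolate, to limit aza-enolisation) to the sulfinyl ketimino ester through a sulfinyl-oxygen-chelated chair transition state, which, with the chosen enantiomer of 3, creates the aza-quaternary carbon (future C9a) as S.

Step 3
Reactants: 7 diethyl (2S)-2-[(tert-butylsulfinyl)amino]-2-(2-oxopentyl)pentanedioate
Product: 9 ethyl (2S)-5-oxo-2-(2-oxopentyl)pyrrolidine-2-carboxylate, via amine hydrochloride 8 (not isolated)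
Conditions: HCl (4 M in dioxane), EtOH, 0 °C; then NaHCO3, EtOH, 70 °C
Reagents that add atoms: none
Why: acidolysis of the N–S bond followed by 5-exo lactamisation of the free amine onto the γ-ester, the only ester that can give an unstrained ring; the quaternary centre is untouched.

Step 4
Reactants: 9 ethyl (2S)-5-oxo-2-(2-oxopentyl)pyrrolidine-2-carboxylate
Product: 10 (5S)-7-ethyl-1-azaspiro[4.4]nonane-2,6,8-trione
Conditions: KOtBu (3 equiv), THF, 0 °C to reflux; then 1 M HCl
Reagents that add atoms: none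
Why: intramolecular Claisen (Dieckmann-type) condensation of the propyl-side ketone enolate onto the neopentyl ester, driven by formation of the 2-ethyl-1,3-dione enolate; the lactam N–H is deprotonated first, which suppresses β-elimination of nitrogen.

Step 5
Reactants: 10 (5S)-7-ethyl-1-azaspiro[4.4]nonane-2,6,8-trione
Product: 11 (5S)-7-ethyl-8-(2-methylpropoxy)-1-azaspiro[4.4]non-7-ene-2,6-dione
Conditions: 2-methylpropan-1-ol, TsOH (cat.), toluene, reflux, Dean–Stark
Reagents that add atoms: 2-methylpropan-1-ol, CC(C)CO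
Why: acid-catalysed enol etherification occurs at the carbonyl remote from the quaternary spiro carbon, leaving the hindered carbonyl (future C9) as the vinylogous-ester ketone.

Step 6
Reactants: 11 (5S)-7-ethyl-8-(2-methylpropoxy)-1-azaspiro[4.4]non-7-ene-2,6-dione
Product: 12 (5S)-7-ethyl-8-(2-methylpropoxy)-1-(prop-2-en-1-yl)-1-azaspiro[4.4]non-7-ene-2,6-dione
Conditions: NaH, CH2=CHCH2Br, DMF, 0 °C to rt
Reagents that add atoms: allyl bromide (3-bromoprop-1-ene), C=CCBr
Why: SN2 N-alkylation of the lactam sodium salt, the N–H being the most acidic site.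

Step 7
Reactants: 12 (5S)-7-ethyl-8-(2-methylpropoxy)-1-(prop-2-en-1-yl)-1-azaspiro[4.4]non-7-ene-2,6-dione
Product: 14 (5S)-8-ethyl-1,9-di(prop-2-en-1-yl)-1-azaspiro[4.4]non-8-ene-2,7-dione, via tertiary allylic alcohol 13 (not isolated)
Conditions: CH2=CHCH2MgBr, CeCl3, THF, −78 °C; then 1 M HCl, THF, rt
Reagents that add atoms: allylmagnesium bromide, C=CC[Mg]Br
Why: Stork–Danheiser sequence, in which carbonyl allylation of the vinylogous-ester ketone (the amide is far less reactive at −78 °C) and acid hydrolysis with dehydration give the transposed enone with C11 as ketone and the allyl group on C9.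

Step 8
Reactants: 14 (5S)-8-ethyl-1,9-di(prop-2-en-1-yl)-1-azaspiro[4.4]non-8-ene-2,7-dione
Product: 15 (9aS)-10-ethyl tricyclic dienone-lactam (C3 and C11 carbonyls; C9=C10 and C6=C7 double bonds)
Conditions: second-generation Grubbs catalyst RuCl2(=CHPh)(PCy3)(H2IMes) (5 mol %), CH2Cl2, 40 °C
Reagents that add atoms: none
Why: ring-closing metathesis of the two terminal alkenes closes the seven-membered ring N4–C5–C6=C7–C8–C9; the tetrasubstituted enone does not take part.

Step 9
Reactants: 15 (9aS)-10-ethyl tricyclic dienone-lactam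
Product: 16 (9R,9aS,10S)-10-ethyl tricyclic keto-lactam (C3 lactam, C11 ketone; H9 and H10 β, ethyl α)
Conditions: H2 (5 atm), 10% Pd/C, EtOAc, rt
Reagents that add atoms: none
Why: heterogeneous hydrogenation saturates C6=C7 and adds H2 cis across the tetrasubstituted C9=C10 bond from the β face, away from the N4–C5–C6 bridge, which gives the cis-fused azepane and the ethyl group cis to C8.

Step 10
Reactants: 16 (9R,9aS,10S)-10-ethyl tricyclic keto-lactam
Product: 20 (9R,9aR,10S)-10-ethyl-12-methylidene keto-lactam, via lithium enolate 17 (not isolated), via Mannich base 18 (not isolated), via trimethylammonium iodide 19 (not isolated)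
Conditions: LiN(iPr)2, THF, −78 °C; CH2=NMe2+ I−, −78 °C to 0 °C; then MeI, MeOH, rt; then NaHCO3 (aq), CH2Cl2
Reagents that add atoms: Eschenmoser's salt (N,N-dimethylmethaniminium iodide), C=[N+](C)C.[I-]
Why: kinetic deprotonation at the C12 methylene (not the ethyl-bearing methine C10), Mannich aminomethylation, quaternisation and mild E1cB elimination give the α-methylene ketone without epimerising C10.

Step 11
Reactants: 20 (9R,9aR,10S)-10-ethyl-12-methylidene keto-lactam
Product: 21 (9R,9aR,10S,11S)-10-ethyl-11-hydroxy-12-methylidene lactam (11α-OH, cis to ethyl)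
Conditions: NaBH4, CeCl3·7H2O, MeOH, −78 °C
Reagents that add atoms: none
Why: Luche 1,2-reduction in which hydride attacks C11 from the β face, anti to the adjacent α-ethyl group and to the concave azepane side.

Step 12
Reactants: 21 (9R,9aR,10S,11S)-10-ethyl-11-hydroxy-12-methylidene lactam
Product: 22 (9R,9aR,10S,11R)-11-acryloyloxy-10-ethyl-12-methylidene lactam (11β-O)
Conditions: acrylic acid, PPh3, DIAD, THF, 0 °C to rt
Reagents that add atoms: acrylic acid (prop-2-enoic acid), C=CC(=O)O
Why: Mitsunobu esterification with SN2 inversion at C11 puts the oxygen on the β face, trans to the ethyl group.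

Step 13
Reactants: 22 (9R,9aR,10S,11R)-11-acryloyloxy-10-ethyl-12-methylidene lactam
Product: 23 (9R,9aR,10S,11R)-butenolide-lactam (lactone B with C12=C13)
Conditions: second-generation Hoveyda–Grubbs catalyst RuCl2(=CH-C6H4-2-OiPr)(H2IMes) (10 mol %), toluene, 90 °C
Reagents that add atoms: none
Why: ring-closing metathesis of the acrylate with the 1,1-disubstituted exocyclic alkene forms the five-membered butenolide with loss of ethene.

Step 14
Reactants: 23 (9R,9aR,10S,11R)-butenolide-lactam
Product: 24 (9R,9aR,10S,11R,12S)-lactone-lactam (cis-fused lactone B, C13 = CH2)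
Conditions: H2 (5 atm), 10% Pd/C, EtOAc, rt
Reagents that add atoms: none
Why: hydrogenation of the butenolide from its convex α face (that of H11) gives the only unstrained, cis-fused bicyclic lactone, so C12 is set by relay from C11.

Step 15
Reactants: 24 (9R,9aR,10S,11R,12S)-lactone-lactam
Product: 26 (9R,9aR,10S,11R,12R,13R)-13-hydroxy lactone-lactam (OH cis to H12), via lithium lactone enolate 25 (not isolated)
Conditions: LiN(SiMe3)2, THF, −78 °C; 3-phenyl-2-(phenylsulfonyl)oxaziridine, −78 °C; then AcOH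
Reagents that add atoms: 3-phenyl-2-(phenylsulfonyl)oxaziridine (Davis reagent), O=S(=O)(N1OC1c1ccccc1)c1ccccc1
Why: the lactone α-CH2 is far more acidic than the lactam α-CH2, and Davis hydroxylation of its enolate occurs on the convex face; this centre is re-enolised in step 17, so its configuration is not critical.

Step 16
Reactants: 26 (9R,9aR,10S,11R,12R,13R)-13-hydroxy lactone-lactam
Product: 27 (9R,9aR,10S,11R,12S,13R)-13-benzyloxy lactone-lactam
Conditions: BnBr, Ag2O, CH2Cl2, rt
Reagents that add atoms: benzyl bromide, BrCc1ccccc1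
Why: Ag2O-promoted Williamson benzylation under non-basic conditions protects the hydroxyl without epimerisation or lactone opening.

Step 17
Reactants: 27 (9R,9aR,10S,11R,12S,13R)-13-benzyloxy lactone-lactam
Product: 29 (9R,9aR,10S,11R,12S,13S)-13-benzyloxy-13-methyl lactone-lactam, via lithium benzyloxy enolate 28 (not isolated)
Conditions: LiN(iPr)2, THF, −78 °C; MeI, DMPU, −78 °C to −40 °C
Reagents that add atoms: iodomethane, CI
Why: enolate alkylation in which MeI approaches the convex face of the cis-fused bicyclic lactone, anti to the quaternary C9a, so the methyl is cis to H12 and the oxygen cis to C9a.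

Step 18
Reactants: 30 3-methylfuran-2(5H)-one
Product: 31 triisopropyl[(3-methylfuran-2-yl)oxy]silane
Conditions: iPr3SiOTf, Et3N, CH2Cl2, 0 °C
Reagents that add atoms: triisopropylsilyl trifluoromethanesulfonate, CC(C)[Si](OS(=O)(=O)C(F)(F)F)(C(C)C)C(C)C
Why: soft enolisation and O-silylation of the butenolide give the aromatic 2-silyloxyfuran, a dienolate equivalent.

Step 19
Reactants: 29 (9R,9aR,10S,11R,12S,13S)-13-benzyloxy-13-methyl lactone-lactam; 31 triisopropyl[(3-methylfuran-2-yl)oxy]silane
Product: 34 (3S,9R,9aR,10S,11R,12S,13S,18S)-13-O-benzyl-19,20-didehydro derivative of the target, via N,O-silyl acetal 32 (not isolated), via iminium 2-nitrobenzoate 33 (not isolated)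
Conditions: IrCl(CO)(PPh3)2 (2 mol %), (Me2HSi)2O, toluene, rt; then 31, 2-nitrobenzoic acid, MeCN, rt
Reagents that add atoms: none
Why: iridium-catalysed hydrosilylation reduces only the tertiary lactam, acid converts the N,O-silyl acetal into the N4=C3 iminium ion, and the intermolecular vinylogous Mannich reaction with the silyloxyfuran forms C3–C18 on the face anti to the C12 branch (lactone B with its benzyloxy group) with the usual threo topicity.

Step 20
Reactants: 34 (3S,9R,9aR,10S,11R,12S,13S,18S)-13-O-benzyl-19,20-didehydro derivative of the target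
Product: 35 target, (3S,9R,9aR,10S,11R,12S,13S,18S,20S)
Conditions: H2 (3 atm), Pd(OH)2/C, EtOH–AcOH (10:1), rt
Reagents that add atoms: none
Why: hydrogenation of the butenolide from the face opposite the C18 substituent gives the cis-18,20 lactone and hydrogenolysis removes the benzyl ether; the acidic medium protonates the amine and prevents C18 epimerisation.

**Compound list**

1 | diethyl 2-oxopentanedioate | CCOC(=O)CCC(=O)C(=O)OCC | starting material
2 | 2-methylpropane-2-sulfinamide (one enantiomer; configuration at sulfur not encoded in the SMILES of 2, 3, 7 and F1–F3) | CC(C)(C)S(N)=O | starting material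
3 | diethyl (E)-2-[(tert-butylsulfinyl)imino]pentanedioate | CCOC(=O)CC\C(C(=O)OCC)=N/S(=O)C(C)(C)C | intermediate
4 | pentan-2-one | CCCC(C)=O | starting material
5 | lithium pent-1-en-2-olate (not isolated) | [Li]OC(=C)CCC | intermediate
6 | triisopropoxytitanium pent-1-en-2-olate (not isolated) | CCCC(=C)O[Ti](OC(C)C)(OC(C)C)OC(C)C | intermediate
7 | diethyl (2S)-2-[(tert-butylsulfinyl)amino]-2-(2-oxopentyl)pentanedioate | CCCC(=O)C[C@](CCC(=O)OCC)(NS(=O)C(C)(C)C)C(=O)OCC | intermediate
8 | diethyl (2S)-2-amino-2-(2-oxopentyl)pentanedioate hydrochloride (not isolated) | CCCC(=O)C[C@](CCC(=O)OCC)(N)C(=O)OCC.Cl | intermediate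
9 | ethyl (2S)-5-oxo-2-(2-oxopentyl)pyrrolidine-2-carboxylate | CCOC(=O)[C@@]1(CC(=O)CCC)CCC(=O)N1 | intermediate
10 | (5S)-7-ethyl-1-azaspiro[4.4]nonane-2,6,8-trione (enolised at the ethyl-bearing carbon) | CCC1C(=O)C[C@@]2(CCC(=O)N2)C1=O | intermediate
11 | (5S)-7-ethyl-8-(2-methylpropoxy)-1-azaspiro[4.4]non-7-ene-2,6-dione | CCC1=C(OCC(C)C)C[C@@]2(CCC(=O)N2)C1=O | intermediate
12 | (5S)-7-ethyl-8-(2-methylpropoxy)-1-(prop-2-en-1-yl)-1-azaspiro[4.4]non-7-ene-2,6-dione | CCC1=C(OCC(C)C)C[C@@]2(CCC(=O)N2CC=C)C1=O | intermediate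
13 | (5S)-7-ethyl-6-hydroxy-8-(2-methylpropoxy)-1,6-di(prop-2-en-1-yl)-1-azaspiro[4.4]non-7-en-2-one (not isolated) | CCC1=C(OCC(C)C)C[C@@]2(CCC(=O)N2CC=C)C1(O)CC=C | intermediate
14 | (5S)-8-ethyl-1,9-di(prop-2-en-1-yl)-1-azaspiro[4.4]non-8-ene-2,7-dione | CCC1=C(CC=C)[C@]2(CCC(=O)N2CC=C)CC1=O | intermediate
15 | (9aS)-10-ethyl tricyclic dienone-lactam (C3 and C11 carbonyls; C9=C10 and C6=C7 double bonds) | CCC1=C2CC=CCN3C(=O)CC[C@]23CC1=O | intermediate
16 | (9R,9aS,10S)-10-ethyl tricyclic keto-lactam (C3 lactam, C11 ketone; H9 and H10 β, ethyl α) | CC[C@@H]1C(=O)C[C@]23CCC(=O)N2CCCC[C@H]13 | intermediate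
17 | lithium C11=C12 enolate of 16 (not isolated) | CC[C@@H]1C(O[Li])=C[C@]23CCC(=O)N2CCCC[C@H]13 | intermediate
18 | 12-(dimethylaminomethyl) derivative of 16 (not isolated) | CC[C@@H]1C(=O)C(CN(C)C)[C@]23CCC(=O)N2CCCC[C@H]13 | intermediate
19 | 12-(trimethylammoniomethyl) derivative of 16 as iodide (not isolated) | CC[C@@H]1C(=O)C(C[N+](C)(C)C)[C@]23CCC(=O)N2CCCC[C@H]13.[I-] | intermediate
20 | (9R,9aR,10S)-10-ethyl-12-methylidene keto-lactam | CC[C@@H]1C(=O)C(=C)[C@]23CCC(=O)N2CCCC[C@H]13 | intermediate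
21 | (9R,9aR,10S,11S)-10-ethyl-11-hydroxy-12-methylidene lactam (11α-OH) | CC[C@@H]1[C@H](O)C(=C)[C@]23CCC(=O)N2CCCC[C@H]13 | intermediate
22 | (9R,9aR,10S,11R)-11-acryloyloxy-10-ethyl-12-methylidene lactam (11β-O) | CC[C@@H]1[C@@H](OC(=O)C=C)C(=C)[C@]23CCC(=O)N2CCCC[C@H]13 | intermediate
23 | (9R,9aR,10S,11R)-butenolide-lactam (lactone B with C12=C13) | CC[C@@H]1[C@H]2OC(=O)C=C2[C@]23CCC(=O)N2CCCC[C@H]13 | intermediate
24 | (9R,9aR,10S,11R,12S)-lactone-lactam (cis-fused lactone B, C13 = CH2) | CC[C@@H]1[C@H]2OC(=O)C[C@H]2[C@]23CCC(=O)N2CCCC[C@H]13 | intermediate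
25 | lithium enolate of lactone 24 (not isolated) | CC[C@@H]1[C@H]2OC(O[Li])=C[C@H]2[C@]23CCC(=O)N2CCCC[C@H]13 | intermediate
26 | (9R,9aR,10S,11R,12R,13R)-13-hydroxy lactone-lactam (OH cis to H12) | CC[C@@H]1[C@H]2OC(=O)[C@H](O)[C@H]2[C@]23CCC(=O)N2CCCC[C@H]13 | intermediate
27 | (9R,9aR,10S,11R,12S,13R)-13-benzyloxy lactone-lactam | CC[C@@H]1[C@H]2OC(=O)[C@H](OCc4ccccc4)[C@H]2[C@]23CCC(=O)N2CCCC[C@H]13 | intermediate
28 | lithium enolate of benzyloxy lactone 27 (not isolated) | CC[C@@H]1[C@H]2OC(O[Li])=C(OCc4ccccc4)[C@H]2[C@]23CCC(=O)N2CCCC[C@H]13 | intermediate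
29 | (9R,9aR,10S,11R,12S,13S)-13-benzyloxy-13-methyl lactone-lactam | CC[C@@H]1[C@H]2OC(=O)[C@@](C)(OCc4ccccc4)[C@H]2[C@]23CCC(=O)N2CCCC[C@H]13 | intermediate
30 | 3-methylfuran-2(5H)-one | CC1=CCOC1=O | starting material
31 | triisopropyl[(3-methylfuran-2-yl)oxy]silane | Cc1ccoc1O[Si](C(C)C)(C(C)C)C(C)C | intermediate
32 | C3 O-silyl hemiaminal of 29 (OSiMe2OSiMe2H on C3; not isolated) | CC[C@@H]1[C@H]2OC(=O)[C@@](C)(OCc4ccccc4)[C@H]2[C@]23CCC(O[Si](C)(C)O[SiH](C)C)N2CCCC[C@H]13 | intermediate
33 | N4=C3 iminium ion from 29 as 2-nitrobenzoate (not isolated) | CC[C@@H]1[C@H]2OC(=O)[C@@](C)(OCc4ccccc4)[C@H]2[C@]23CCC=[N+]2CCCC[C@H]13.[O-]C(=O)c1ccccc1[N+](=O)[O-] | intermediate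
34 | (3S,9R,9aR,10S,11R,12S,13S,18S)-13-O-benzyl-19,20-didehydro derivative of the target (3-methylbutenolide on C3) | CC[C@@H]1[C@H]2OC(=O)[C@@](C)(OCc5ccccc5)[C@H]2[C@]23CC[C@@H]([C@@H]4C=C(C)C(=O)O4)N2CCCC[C@H]13 | intermediate
35 | target, (3S,9R,9aR,10S,11R,12S,13S,18S,20S) | CC[C@@H]1[C@H]2OC(=O)[C@@](C)(O)[C@H]2[C@]23CC[C@@H]([C@@H]4C[C@H](C)C(=O)O4)N2CCCC[C@H]13 | target

**Totals**

Total steps: 20. Longest linear sequence: 19 steps (steps 1 to 17, then 19 and 20; step 18 makes the second fragment).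

**Steps most likely to fail**

Step 2. The ketimino ester is enolisable, so the enolate may deprotonate it instead of adding, or the facial control may be poor. The fallback sets out from 3, as the enantiomer that gives (2S)-F1, and comes back at 7. An indium-mediated Barbier allylation (CH2=CHCH2Br, indium powder (In), THF, rt, neutral medium) gives diethyl (2S)-2-[(tert-butylsulfinyl)amino]-2-(prop-2-en-1-yl)pentanedioate F1. Oxidative cleavage (OsO4 cat., NaIO4, 2,6-lutidine, dioxane–water) gives diethyl (2S)-2-[(tert-butylsulfinyl)amino]-2-(2-oxoethyl)pentanedioate F2. Aldehyde-selective addition of n-PrMgBr (2 equiv, THF, −78 °C) gives diethyl (2S)-2-[(tert-butylsulfinyl)amino]-2-(2-hydroxypentyl)pentanedioate F3 as carbinol epimers, and Dess–Martin oxidation returns to 7.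

Step 9. The tetrasubstituted enone may hydrogenate slowly, from the wrong face, or with epimerisation at C10. The fallback sets out from 15 and comes back at 16. Luche reduction (NaBH4, CeCl3·7H2O, MeOH) gives the (9aS,11S)-11β-hydroxy dienol F4 together with its (9aS,11R)-11α-epimer F5, which is returned to 15 with MnO2. Hydroxyl-directed hydrogenation of F4 with [Ir(cod)(PCy3)(py)]PF6 and H2 in CH2Cl2 delivers both hydrogens to the β face and saturates C6=C7, giving the (9R,9aS,10S,11S)-11β-hydroxy lactam F6. Dess–Martin oxidation returns to 16.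

Step 13. Metathesis onto a 1,1-disubstituted alkene next to the quaternary C9a may stall. The fallback sets out from 21 and comes back at 23. Mitsunobu esterification with (diethoxyphosphoryl)acetic acid (PPh3, DIAD, THF) gives the (9R,9aR,10S,11R)-11-[(diethoxyphosphoryl)acetoxy]-10-ethyl-12-methylidene lactam F7 with inversion. Ozonolysis (O3, CH2Cl2–MeOH, −78 °C; Me2S) gives the (9R,9aR,10S,11R)-11-[(diethoxyphosphoryl)acetoxy]-10-ethyl-12-oxo lactam F8. Intramolecular Horner–Wadsworth–Emmons olefination (LiCl, iPr2NEt, MeCN) closes the butenolide 23.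

**Further compounds**

F1 | step 2 | diethyl (2S)-2-[(tert-butylsulfinyl)amino]-2-(prop-2-en-1-yl)pentanedioate | C=CC[C@](CCC(=O)OCC)(NS(=O)C(C)(C)C)C(=O)OCC
F2 | step 2 | diethyl (2S)-2-[(tert-butylsulfinyl)amino]-2-(2-oxoethyl)pentanedioate | O=CC[C@](CCC(=O)OCC)(NS(=O)C(C)(C)C)C(=O)OCC
F3 | step 2 | diethyl (2S)-2-[(tert-butylsulfinyl)amino]-2-(2-hydroxypentyl)pentanedioate (carbinol epimers) | CCCC(O)C[C@](CCC(=O)OCC)(NS(=O)C(C)(C)C)C(=O)OCC
F4 | step 9 | (9aS,11S)-10-ethyl-11β-hydroxy tricyclic diene-lactam (C9=C10, C6=C7) | CCC1=C2CC=CCN3C(=O)CC[C@]23C[C@@H]1O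
F5 | step 9 | (9aS,11R)-10-ethyl-11α-hydroxy tricyclic diene-lactam (C9=C10, C6=C7) | CCC1=C2CC=CCN3C(=O)CC[C@]23C[C@H]1O
F6 | step 9 | (9R,9aS,10S,11S)-10-ethyl-11β-hydroxy tricyclic lactam | CC[C@@H]1[C@@H](O)C[C@]23CCC(=O)N2CCCC[C@H]13
F7 | step 13 | (9R,9aR,10S,11R)-11-[(diethoxyphosphoryl)acetoxy]-10-ethyl-12-methylidene lactam | CC[C@@H]1[C@@H](OC(=O)CP(=O)(OCC)OCC)C(=C)[C@]23CCC(=O)N2CCCC[C@H]13
F8 | step 13 | (9R,9aR,10S,11R)-11-[(diethoxyphosphoryl)acetoxy]-10-ethyl-12-oxo lactam | CC[C@@H]1[C@@H](OC(=O)CP(=O)(OCC)OCC)C(=O)[C@]23CCC(=O)N2CCCC[C@H]13
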